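- With [Q] charged at 0.80 M in both runs and [X] charged at 34 mM in blue against 23 mM in ochre, the two runs differ in their catalyst charge, so they can be laid on one scale.

| flask | Q | X | remark | time |
|---|---|---|---|---|
| blue | 0.80 M | 34 mM | the very flask that is asked about, followed so far |  |
| ochre | 0.80 M | 23 mM | run made earlier |  |
| flask | 0.80 M | 34 mM |  | 25 h |

| run | time / h | Z / % | Q / % |
|---|---|---|---|
| blue | 2.00 | 21.9 | 44.1 |
| blue | 3.00 | 26.7 | 31.5 |
| blue | 6.00 | 35.0 | 18.9 |
| blue | 10.0 | 42.6 | 15.4 |
| blue | 15.0 | 43.7 | 13.7 |
| blue | 25.0 | 48.5 | 14.4 |
| ochre | 1.33 | 10.9 | 60.8 |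
| ochre | 3.00 | 19.0 | 37.1 |
| ochre | 6.00 | 25.5 | 23.5 |
| ochre | 10.0 | 28.9 | 19.6 |
| ochre | 12.0 | 32.1 | 19.8 |
| ochre | 20.0 | 36.4 | 18.5 |

(standard deviation of a reading: 1 percentage point)

- Z that was removed still counts
- the numbers in the tables scatter with a standard deviation of 1 percentage point
- additions bring no volume worth counting

- summer: at 25 h take out 90% of the Z then present, then wait 12 h
- winter: at 25 h add X, 50.0% of the amount charged, then wait 12 h
- autumn: at 25 h add Q, 50.0% of the amount charged, then wait 12 h
- dawn: change nothing and wait 12 h more

- Z, in percent of the Q first charged, at 25 h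
- which option adds most Z ("none" when 2 percentage points or less is all one gets) (summer / winter / autumn / dawn / none)
- Z present, with what was taken out counted in, in percent of the Q first charged, after summer
- Z present, with what was taken out counted in, in percent of the Q first charged, after dawn

- The scale is the catalyst clock τ, the natural logarithm of the charge's share not yet Z, sign turned, divided by the [X] charged, which in blue at 25.0 h reads 0.0195 /mM; it is the pseudo-first-order way of counting a pool drained in step with working X.
- In the first instants, at 2.00 h, blue holds Q 44.1% and Z 21.9%, so 34.0% of the charge already sits in something unseen, more than the Z.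
- At 3.00 h the clock reads 0.00914 /mM in blue and 0.00916 /mM in ochre, and at 6.00 h it reads 0.0127 /mM and 0.0128 /mM, so the two charges keep one time.
- In the middle, blue's clock reaches 0.0169 /mM at 15.0 h, gaining less per hour after 6.00 h than before it, which reads as working X being lost.
- At the end, blue's Q stands at 13.7% and then 14.4%, level within the scatter, while Z still climbs and the unseen share falls to 37.1%, so that share reads as paying back into Q.
- The reckoning here sets ochre's clock at 20.0 h, 0.0197 /mM, on the blue charge and gets 48.8% for blue at that same hour, an estimate that stands beside blue's own reading of 48.5% at 25.0 h, each reading scattering by 1 percentage point.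
- The forecast gives 47.5% (46.2% to 48.8%), 50% after summer, 49.8% after dawn, and winter as best: “Fresh X gives about +8–9, so winter is best.”
- The flask gives 48.8%, 50.7% after summer, 50.7% after dawn, and winter as best with 9.1 points, against 4.9 points for autumn, so the forecast held.

    Q + X → X + Z (k = 0.00140 /M/s)
    Q ⇌ J (K = 2.50, k = 8.00 × 10⁻⁵ /s)
    X → E (k = 2.50 × 10⁻⁵ /s)

- The blue flask's clock stands at 0.0197 /mM at 25.0 h, with J at 37.1% of the charge against Q at 14.0% and X at 10.5% of its own charge. The main reason for where Z stands in this flask is the turning of Q into J, both ways: with it taken away, Z at 25.0 h reads 81.8% against 48.8%. Set on the neighbour flask charged with 0.0085 M of X, blue's clock τ gives 15.3% at the same hour, and that neighbour holds Z at 16.4%.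

The readings were generated by integration from invented constants.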